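**Main step.** If the main step stands alone, the rate of making left-handed product is proportional to free catalyst, so one percent more catalyst charged gives one percent more rate and the apparent order in catalyst is one.

in all of them: left-handed substrate 0.088 M; right-handed substrate 0.088 M; free catalyst 0.97 mM; impurity 0.45 mM

| run | partner | remark |
|---|---|---|
| oak | 0.066 M | run made earlier |
| birch | 0.26 M | run made earlier |
| flask | 0.132 M |  |

- oak (time / min: left-handed product / %): 10.0: 3.5; 25.0: 7.1; 50.0: 10.7; 80.0: 14.2; 120: 16.7
- birch (time / min: left-handed product / %): 20.0: 19.6; 40.0: 28.9; 60.0: 34.6; 80.0: 37.7; 120: 42.4

(readings scatter by 0.3 percentage points)

- apparent order in free catalyst when 10 % of the left-handed substrate and right-handed substrate together are converted (percent change of the rate of making left-handed product for one percent more free catalyst charged)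
- apparent order in partner when 10 % of the left-handed substrate and right-handed substrate together are converted (percent change of the rate of making left-handed product for one percent more partner charged)

- free catalyst is single-handed; left-handed substrate and right-handed substrate are mirror images of each other, charged as a racemate, each of them at the stated concentration
- what was read earlier has a scatter of 0.3 percentage points, one standard deviation
- reactions considered so far: partner + free catalyst + left-handed substrate -> free catalyst + left-handed product; partner + free catalyst + right-handed substrate -> free catalyst + right-handed product; free catalyst <-> dormant form; free catalyst + impurity -> spent catalyst
- no earlier run changes the charge of free catalyst; that part of a forecast is a guess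

Neither oak nor birch changes the catalyst charge, so their readings give no order in catalyst, and that order has to be reckoned from the charges.

**Impurity added.** Each impurity takes one free catalyst into spent catalyst. Provided this is over by the moment of looking, the flask works with the charge minus the impurity, 0.520 mM. Extra catalyst charged meets no extra impurity, so it goes wholly to this working remainder, whose percent change is larger than the percent change of the charge. The ratio of the two percent changes is the titration gain 1.87: catalyst charged divided by catalyst charged minus impurity charged, which is the apparent order in catalyst once the impurity has finished.

**Dormant form.** Free catalyst and the dormant form, an off-cycle form, exchange by first-order steps, so at a given time the same fraction of the working catalyst stands aside at any charge. At one and the same time that fraction cancels in a percent change, but the order is taken at one conversion, which more catalyst charged reaches earlier, while the dormant form is still growing, so the 1.87 reckoned here for the flask stands as a slightly low estimate of the order.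

**The forecast.** The forecast gives 1.6 for catalyst and 1.1 for partner, and of the impurity it says “The steady rates favour fast titration.” Its catalyst order is lower than the gain reckoned here.

**Flask result.** The flask gives an apparent order of 1.9 in free catalyst and 1.2 in partner, on these steps:

    partner + free catalyst + left-handed substrate → free catalyst + left-handed product (k = 12400 M⁻² h⁻¹)
    partner + free catalyst + right-handed substrate → free catalyst + right-handed product (k = 6790 M⁻² h⁻¹)
    free catalyst ⇌ dormant form (K = 0.360, k = 0.258 h⁻¹)
    free catalyst + impurity → spent catalyst (k = 1.12 × 10⁵ M⁻¹ h⁻¹)

**Impurity's work.** In the flask, the turning of free catalyst and impurity into spent catalyst has the largest single effect on the catalyst order, and the gain of 1.87 stands beside the flask's 1.9. At 0.300 h the impurity stands at 0 % of its charge and spent catalyst holds 46.4 % of the catalyst charged. With the impurity's turning of free catalyst into spent catalyst taken away from the flask, the simulated run gives an order of 1.0 and, at 10 % conversion, a rate 1.90 times the actual one.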